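## Retrosynthetic overview

1. The C2–C1′ bond and the C2 hemiketal stereocentre are disconnected together (retro-Claisen) to a 2-hydroxy-3-(allyloxy)benzofuran, which is the O–H insertion product of diazo lactone 6 and tertiary allylic alcohol 13 under light.
2. Alcohol 13 comes from (R)-(−)-linalool, whose carbinol carbon is the only bought stereocentre and is relayed to C2. The chain is completed by C8 allylic oxidation, C8–C9 alkenyl addition and oxidation to the dienone.
3. Diazo lactone 6 comes from 4-methylbenzofuran-2(3H)-one by diazo transfer. The lactone comes from 2,3-dimethylphenol via its carbamate (lateral lithiation and 1,4-carbamoyl shift).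
4. Ring order: the benzofuranone (the only ring) is closed first as the lactone in step 2. The key step then swaps its oxidation pattern: lactone C2 becomes the hemiketal and C3 becomes the ketone.

Assumption: the C2 hemiketal keeps its configuration under neutral or weakly acidic aprotic conditions (base would open it to the 1,2-diketone and racemise it), so no base touches it once formed; (R)-(−)-linalool of ≥97% ee is used.

## Route

Step 1
Reactants: 1 2,3-dimethylphenol; 2 N,N-diethylcarbamoyl chloride
Product: 3 2,3-dimethylphenyl N,N-diethylcarbamate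
Conditions: NaH, THF, 0 °C → reflux
Reagents that add atoms: none
Why: O-acylation of the sodium phenoxide (carbamate formation) is routine and installs both the directing group and the carbon that becomes the lactone carbonyl.

Step 2
Reactants: 3 2,3-dimethylphenyl N,N-diethylcarbamate
Product: 5 4-methyl-1-benzofuran-2(3H)-one, via amide 4 (not isolated)
Conditions: LDA (2.5 equiv), THF, −78 °C → rt; then TFA, PhMe, reflux
Reagents that add atoms: none
Why: LDA deprotonates the ortho-methyl group (lateral lithiation; the meta-methyl is out of reach), the benzylic anion takes over the carbamoyl group (anionic homologous Fries rearrangement, 1,4-O→C shift), and acid closes the phenol onto the amide with loss of diethylamine (lactonisation).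

Step 3
Reactants: 5 4-methyl-1-benzofuran-2(3H)-one
Product: 6 3-diazo-4-methyl-1-benzofuran-2(3H)-one
Conditions: p-ABSA, Et3N, MeCN, 0 °C → rt, N2, dark
Reagents that add atoms: 4-acetamidobenzenesulfonyl azide (p-ABSA), CC(=O)Nc1ccc(cc1)S(=O)(=O)N=[N+]=[N-]
Why: Regitz diazo transfer to the doubly activated (aryl and lactone) C3 methylene, as is routine for benzofuran-2(3H)-one itself.

Step 4
Reactants: 7 (R)-(−)-linalool
Product: 8 (2E,6R)-6-hydroxy-2,6-dimethylocta-2,7-dienal
Conditions: SeO2 (1.2 equiv), 1,4-dioxane/EtOH 9:1, 80 °C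
Reagents that add atoms: selenium dioxide, O=[Se]=O
Why: Riley allylic oxidation (ene reaction then [2,3]-shift) attacks the E-methyl of the trisubstituted alkene selectively and leaves the vinyl group and the tertiary carbinol stereocentre untouched.

Step 5
Reactants: 8 (2E,6R)-6-hydroxy-2,6-dimethylocta-2,7-dienal; 9 2-methyl-2-(trimethylsilyloxy)but-3-yne
Product: 12 (3R,6E,9E)-3,7,11-trimethyl-11-(trimethylsilyloxy)dodeca-1,6,9-triene-3,8-diol (both C8 epimers), via alkenylzirconocene 10 (not isolated), via alkenylzinc 11 (not isolated)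
Conditions: 9 (2.5 equiv), Cp2Zr(H)Cl, CH2Cl2, rt; Me2Zn, −65 °C; then 8, 0 °C; sat. NH4Cl
Reagents that add atoms: none
Why: Wipf hydrozirconation, Zr→Zn transmetalation and 1,2-addition to the enal; syn hydrozirconation fixes the 9E alkene, the excess reagent covers the free tertiary OH, and the C8 epimer mixture is erased in step 6.

Step 6
Reactants: 12 (3R,6E,9E)-3,7,11-trimethyl-11-(trimethylsilyloxy)dodeca-1,6,9-triene-3,8-diol
Product: 13 (3R,6E,9E)-3-hydroxy-3,7,11-trimethyl-11-(trimethylsilyloxy)dodeca-1,6,9-trien-8-one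
Conditions: activated MnO2 (20 equiv), CH2Cl2, rt
Reagents that add atoms: none
Why: MnO2 oxidises only the doubly allylic secondary alcohol (allylic alcohol oxidation); the tertiary alcohol and the tertiary silyl ether cannot react.

Step 7
Reactants: 13 (3R,6E,9E)-3-hydroxy-3,7,11-trimethyl-11-(trimethylsilyloxy)dodeca-1,6,9-trien-8-one; 6 3-diazo-4-methyl-1-benzofuran-2(3H)-one
Product: 16 (2R)-2-hydroxy-2-[(2E,6E,9E)-11-hydroxy-3,7,11-trimethyl-8-oxododeca-2,6,9-trien-1-yl]-4-methyl-1-benzofuran-3(2H)-one, via enol ether 14 (not isolated), via silyl ether 15 (not isolated)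
Conditions: 6 (1.5 equiv, slow addition), 450 nm LEDs, CH2Cl2, 4 Å MS, 20 → 40 °C; then HF·pyridine, pyridine, THF, 0 °C; AgNO3–SiO2 chromatography
Reagents that add atoms: none
Why: Proposed new method: metal-free 450 nm photolysis of diazo lactone 6 should give a free singlet carbene that the tertiary O–H of 13 captures as an oxonium ylide, whose 1,4-proton shift to the lactone oxygen gives the aromatic enol 14 (a 2-hydroxybenzofuran, i.e. an allyl vinyl ether with an OH donor on its terminus), which in the acid- and base-free medium should undergo Claisen rearrangement faster than it tautomerises, forming C2–C1′ and turning the former lactone carbon into the hemiketal; in the chair with the C3′ chain equatorial the (3R) carbinol is relayed to (2R) together with the 2′E alkene, while the methyl-equatorial chair gives the separable (2S,2′Z) isomer (E:Z about 2–3:1 expected); the closest known reactions are the Rh(II)-carbenoid O–H insertion/Claisen sequence of α-diazo ketones with allylic alcohols and the blue-light O–H insertion of aryldiazoacetates; buffered HF·pyridine then removes the tertiary TMS ether without base.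

## Compound list

1 | 2,3-dimethylphenol | Cc1cccc(O)c1C | starting material
2 | N,N-diethylcarbamoyl chloride | CCN(CC)C(Cl)=O | starting material
3 | 2,3-dimethylphenyl N,N-diethylcarbamate | CCN(CC)C(=O)Oc1cccc(C)c1C | intermediate
4 | N,N-diethyl-2-(2-hydroxy-6-methylphenyl)acetamide | CCN(CC)C(=O)Cc1c(C)cccc1O | intermediate
5 | 4-methyl-1-benzofuran-2(3H)-one | Cc1cccc2OC(=O)Cc12 | intermediate
6 | 3-diazo-4-methyl-1-benzofuran-2(3H)-one | Cc1cccc2OC(=O)C(=[N+]=[N-])c12 | intermediate
7 | (R)-(−)-linalool, (3R)-3,7-dimethylocta-1,6-dien-3-ol | C=C[C@](C)(O)CCC=C(C)C | starting material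
8 | (2E,6R)-6-hydroxy-2,6-dimethylocta-2,7-dienal | C=C[C@](C)(O)CC/C=C(\C)C=O | intermediate
9 | 2-methyl-2-(trimethylsilyloxy)but-3-yne | C#CC(C)(C)O[Si](C)(C)C | starting material
10 | (E)-chlorobis(cyclopentadienyl)[3-methyl-3-(trimethylsilyloxy)but-1-en-1-yl]zirconium | C[Si](C)(C)OC(C)(C)/C=C/[Zr](Cl)(C1C=CC=C1)C1C=CC=C1 | intermediate
11 | (E)-methyl[3-methyl-3-(trimethylsilyloxy)but-1-en-1-yl]zinc | C[Zn]/C=C/C(C)(C)O[Si](C)(C)C | intermediate
12 | (3R,6E,9E)-3,7,11-trimethyl-11-(trimethylsilyloxy)dodeca-1,6,9-triene-3,8-diol (C8 epimers) | C=C[C@](C)(O)CC/C=C(\C)C(O)/C=C/C(C)(C)O[Si](C)(C)C | intermediate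
13 | (3R,6E,9E)-3-hydroxy-3,7,11-trimethyl-11-(trimethylsilyloxy)dodeca-1,6,9-trien-8-one | C=C[C@](C)(O)CC/C=C(\C)C(=O)/C=C/C(C)(C)O[Si](C)(C)C | intermediate
14 | 4-methyl-3-{[(3R,6E,9E)-3,7,11-trimethyl-8-oxo-11-(trimethylsilyloxy)dodeca-1,6,9-trien-3-yl]oxy}-1-benzofuran-2-ol | C=C[C@](C)(Oc1c(O)oc2cccc(C)c12)CC/C=C(\C)C(=O)/C=C/C(C)(C)O[Si](C)(C)C | intermediate
15 | (2R)-2-hydroxy-4-methyl-2-[(2E,6E,9E)-3,7,11-trimethyl-8-oxo-11-(trimethylsilyloxy)dodeca-2,6,9-trien-1-yl]-1-benzofuran-3(2H)-one | C/C(=C\C[C@@]1(O)Oc2cccc(C)c2C1=O)CC/C=C(\C)C(=O)/C=C/C(C)(C)O[Si](C)(C)C | intermediate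
16 | (2R)-2-hydroxy-2-[(2E,6E,9E)-11-hydroxy-3,7,11-trimethyl-8-oxododeca-2,6,9-trien-1-yl]-4-methyl-1-benzofuran-3(2H)-one | C/C(=C\C[C@@]1(O)Oc2cccc(C)c2C1=O)CC/C=C(\C)C(=O)/C=C/C(C)(C)O | target

## Step count and risks

Total steps: 7. Longest linear sequence: 4 (steps 1, 2, 3, 7 or steps 4, 5, 6, 7).

**Step 7 (proposed new step).** The enol 14 may tautomerise to the lactone before it rearranges. The ylide may instead undergo a direct [2,3]-shift to the 3-allyl-3-hydroxy lactone. The peri-methyl group hinders capture of the carbene. The Me/CH2 difference at C3′ limits E:Z, so part of the material is lost as the (2S,2′Z) isomer.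

Fallback with known chemistry, setting out from 6 and 13 and rejoining at 16: Rh2(OAc)4-catalysed O–H insertion (CH2Cl2, rt, slow addition of 6) gives the α-alkoxy lactone, 4-methyl-3-{[(3R,6E,9E)-3,7,11-trimethyl-8-oxo-11-(trimethylsilyloxy)dodeca-1,6,9-trien-3-yl]oxy}-1-benzofuran-2(3H)-one F1. Soft enolisation with TMSCl and Et3N traps it as the silyl ketene acetal, the 2-(trimethylsilyloxy)benzofuran F2. Warming F2 in toluene gives the Ireland-type Claisen rearrangement through the same chair to the bis-silyl ether, (2S)-4-methyl-2-(trimethylsilyloxy)-2-[(2E,6E,9E)-3,7,11-trimethyl-8-oxo-11-(trimethylsilyloxy)dodeca-2,6,9-trien-1-yl]-1-benzofuran-3(2H)-one F3. F3 has the same spatial arrangement as 16 (the descriptor changes only because OSi outranks OAr), and its hemiketal is locked against ring opening. Buffered HF·pyridine removes both silyl groups to give 16.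

**Step 5.** The alkenylzinc must add to an enal that carries a free tertiary alcohol, and the tertiary TMS ether must survive the work-up.

Fallback setting out from 8 and 9 and rejoining at 12: the lithium acetylide of 9 (n-BuLi, THF, −78 °C, 2.2 equiv) adds to 8 to give the propargylic diol, (3R,6E)-3,7,11-trimethyl-11-(trimethylsilyloxy)dodeca-1,6-dien-9-yne-3,8-diol F4. Red-Al in THF at 0 °C reduces the propargylic alcohol by trans-hydroalumination to the 9E allylic alcohol 12.

**Step 4.** SeO2 oxidation of linalool gives only moderate yields, with 8-hydroxylinalool and over-oxidation products alongside.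

Fallback setting out from 7 and rejoining at 8: ozonolysis with one equivalent of O3 (CH2Cl2/MeOH, −78 °C, then Me2S) cleaves only the electron-rich trisubstituted alkene and gives the lactol, (5R)-5-ethenyl-5-methyloxolan-2-ol F5. Wittig olefination of its open hydroxy-aldehyde form with commercial 2-(triphenylphosphoranylidene)propanal (PhMe, 80 °C) gives the E-enal 8.

## Further compounds

F1 | step 7 | 4-methyl-3-{[(3R,6E,9E)-3,7,11-trimethyl-8-oxo-11-(trimethylsilyloxy)dodeca-1,6,9-trien-3-yl]oxy}-1-benzofuran-2(3H)-one (C3 epimers) | C=C[C@](C)(OC1C(=O)Oc2cccc(C)c12)CC/C=C(\C)C(=O)/C=C/C(C)(C)O[Si](C)(C)C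
F2 | step 7 | trimethyl[(4-methyl-3-{[(3R,6E,9E)-3,7,11-trimethyl-8-oxo-11-(trimethylsilyloxy)dodeca-1,6,9-trien-3-yl]oxy}-1-benzofuran-2-yl)oxy]silane | C=C[C@](C)(Oc1c(O[Si](C)(C)C)oc2cccc(C)c12)CC/C=C(\C)C(=O)/C=C/C(C)(C)O[Si](C)(C)C
F3 | step 7 | (2S)-4-methyl-2-(trimethylsilyloxy)-2-[(2E,6E,9E)-3,7,11-trimethyl-8-oxo-11-(trimethylsilyloxy)dodeca-2,6,9-trien-1-yl]-1-benzofuran-3(2H)-one | C/C(=C\C[C@@]1(O[Si](C)(C)C)Oc2cccc(C)c2C1=O)CC/C=C(\C)C(=O)/C=C/C(C)(C)O[Si](C)(C)C
F4 | step 5 | (3R,6E)-3,7,11-trimethyl-11-(trimethylsilyloxy)dodeca-1,6-dien-9-yne-3,8-diol (C8 epimers) | C=C[C@](C)(O)CC/C=C(\C)C(O)C#CC(C)(C)O[Si](C)(C)C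
F5 | step 4 | (5R)-5-ethenyl-5-methyloxolan-2-ol (anomers) | C=C[C@@]1(C)CCC(O)O1
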